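**Retrosynthetic overview**

1. Target 11 ⇐ benzyl ether 10 (hydrogenolysis). 10 ⇐ racemic spiro tetraketone 8 + MeOH: the cyclopentenone ring of 10 comes from contraction of the six-membered carbocycle C5–C10 of 8, with C6 leaving the ring as CO2Me. This is a benzilic ester rearrangement that runs stepwise through the achiral, ring-opened keto ester 9, so both enantiomers of 8 converge on one product (modelled on the presumed flavone → spiroketone biogenesis). Both stereocentres are set here by a chiral Cu(II) catalyst.
2. Enabling feature: in 8 the spiro carbon C5 carries the ring oxygen O1 and lies between the furanone C4=O and the ring C10=O, so as a leaving carbanion it is an aromatic 3-hydroxyfuran. Next to it sits the vicinal C6/C7 dione: C6 takes up methanol and C7 becomes the α-keto ester electrophile for re-closure onto C5.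
3. 8 ⇐ flavone-5,8-quinone 4a,8a-epoxide 6 (acid; the oxygen moves from C8a to C4a and the pyranone becomes the spiro-3(2H)-furanone) ⇐ quinone 5 (nucleophilic epoxidation) ⇐ flavone 4 (CAN) ⇐ chalcone 3 ⇐ 1 + 2.
4. Ring order: A-ring from 1 (later the carbocycle); pyranone (step 2); epoxide (step 4); furanone (step 5); cyclopentenone by ring contraction (step 6).

Key step: step 6

Remark: 1 is taken as a catalogue building block. Compounds 6, 7 and 8 are racemates on purpose (the SMILES of 6 shows one enantiomer of the cis-epoxide), because their stereocentres are erased in step 6.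

**Step 1**
Reactants: 1 2'-hydroxy-3',4',5',6'-tetramethoxyacetophenone; 2 4-(benzyloxy)benzaldehyde
Product: 3 (E)-3-[4-(benzyloxy)phenyl]-1-(2-hydroxy-3,4,5,6-tetramethoxyphenyl)prop-2-en-1-one
Conditions: KOH (50% aq), EtOH, rt
Reagents that add atoms: none
Why: Claisen–Schmidt condensation; the non-enolisable aldehyde can only be the acceptor and E1cB dehydration gives the E-enone, while any flavanone formed by reversible oxa-Michael closure is carried to the same flavone in step 2.

**Step 2**
Reactants: 3 (E)-3-[4-(benzyloxy)phenyl]-1-(2-hydroxy-3,4,5,6-tetramethoxyphenyl)prop-2-en-1-one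
Product: 4 2-[4-(benzyloxy)phenyl]-5,6,7,8-tetramethoxy-4H-chromen-4-one
Conditions: I2 (10 mol%), DMSO, 120 °C
Reagents that add atoms: none
Why: Iodine-catalysed oxidative cyclisation of a 2'-hydroxychalcone to the flavone (oxa-Michael closure, α-iodination, loss of HI, with DMSO as terminal oxidant); the benzyl and methyl ethers are inert.

**Step 3**
Reactants: 4 2-[4-(benzyloxy)phenyl]-5,6,7,8-tetramethoxy-4H-chromen-4-one
Product: 5 2-[4-(benzyloxy)phenyl]-6,7-dimethoxy-4H-chromene-4,5,8-trione
Conditions: CAN (2.5 equiv), MeCN–H2O 4:1, 0 °C
Reagents that add atoms: water, O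
Why: Cerium(IV) oxidative demethylation of a para-dimethoxyarene to the p-quinone; only the 5,8-methoxy pair of the A-ring is para-related, so the 6,7-methoxy groups remain as vinylogous esters, and the benzyl ether on the electron-poor B-ring should survive.

**Step 4**
Reactants: 5 2-[4-(benzyloxy)phenyl]-6,7-dimethoxy-4H-chromene-4,5,8-trione
Product: 6 rac-(4aR,8aR)-2-[4-(benzyloxy)phenyl]-4a,8a-epoxy-6,7-dimethoxy-4a,8a-dihydro-4H-chromene-4,5,8-trione
Conditions: t-BuOOH (1.5 equiv), DBU (1.1 equiv), CH2Cl2, 0 °C
Reagents that add atoms: tert-butyl hydroperoxide, CC(C)(C)OO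
Why: Weitz–Scheffer nucleophilic epoxidation of a quinone double bond; the peroxide adds at C8a, the β-carbon of the doubly acyl-activated C4a=C8a bond (far more electrophilic than the dimethoxy-substituted C6=C7 bond or chromone C2), and the C4a 1,3-dicarbonyl enolate closes on O–O, giving the necessarily cis, racemic epoxide.

**Step 5**
Reactants: 6 rac-(4aR,8aR)-2-[4-(benzyloxy)phenyl]-4a,8a-epoxy-6,7-dimethoxy-4a,8a-dihydro-4H-chromene-4,5,8-trione
Product: 8 2-[4-(benzyloxy)phenyl]-8,9-dimethoxy-1-oxaspiro[4.5]deca-2,8-diene-4,6,7,10-tetrone (racemic), via hydroxy trione 7 (not isolated)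
Conditions: TsOH·H2O (20 mol%), MeCN, rt
Reagents that add atoms: water, O
Why: Acid hydrolysis of an enol-ether (ketal-type) epoxide to an α-hydroxy ketone, as in the Rubottom oxidation, followed by the standard cyclodehydration of an α'-hydroxy 1,3-diketone to a 3(2H)-furanone: the epoxide opens at the O1-stabilised C8a, water adds and the hemiketal collapses to the C8a ketone with release of the side-chain enol (7), and the tertiary C4a–OH then closes 5-exo-trig on the aryl ketone and loses water, so only catalytic water is needed and the single stereocentre of 8 is racemic.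

**Step 6**
Reactants: 8 2-[4-(benzyloxy)phenyl]-8,9-dimethoxy-1-oxaspiro[4.5]deca-2,8-diene-4,6,7,10-tetrone (racemic)
Product: 10 methyl (5S,6R)-2-[4-(benzyloxy)phenyl]-6-hydroxy-7,8-dimethoxy-4,9-dioxo-1-oxaspiro[4.4]nona-2,7-diene-6-carboxylate, via keto ester 9 (not isolated)
Conditions: [Cu((R,R)-t-Bu-box)](OTf)2 (10 mol%), MeOH (5 equiv), CH2Cl2, −20 °C
Reagents that add atoms: methanol, CO
Why: Proposed new method: methanol adds to C6 of 8, the only carbonyl that is not a vinylogous ester and is further activated by the adjacent C7=O and by Cu(II) chelation of the C6/C7 dione, and the hemiketal fragments through a six-membered, β-keto-acid-type transition state (retro-Claisen) because C5 departs as an aromatic, internally hydrogen-bonded 2-acyl-3-hydroxyfuran (an isomaltol-type carbon acid), which destroys the stereocentre of 8 and gives the achiral keto ester 9. In 9 the new ester and the former C7 ketone form the five-membered α-keto ester chelate of the chiral Cu(II)–bis(oxazoline) Lewis acid, and furan C2 adds to this ketone in a 5-(enolexo)-exo-trig aldol (Friedel–Crafts-type) closure, so the six-membered carbocycle is contracted to the cyclopentenone with C6 extruded as CO2Me, i.e. a benzilic ester rearrangement run stepwise. The closest known reaction types are the alkoxide-mediated benzilic ester ring contraction of cyclic 1,2-diones, Lewis-acid-catalysed retro-Claisen alcoholysis of 1,3-diketones, and Cu(II)–box-catalysed enantioselective aldol, ene and Friedel–Crafts additions of enol-type nucleophiles and furans to chelated α-keto esters. C-6 of 10 is set by the ligand: in the square-planar chelate one face of the ketone is shielded by a tert-butyl group, and the (R,R) ligand is chosen because the established chelate model for pyruvate aldol additions predicts that it leaves the Re face open (6R), the enantiomeric ligand being at hand should the sense prove opposite. C-5 is set relative to C-6 in the same closure: the intramolecular O–H···O=C hydrogen bond should keep the acylhydroxyfuran U-shaped so that the tether reaches the ketone from the side of the ring oxygen, and the Cu-bound ester should then point away from the furan and its aryl group while the small ketone oxygen lies over the ring-oxygen side, which gives OH cis to O1 (5S). The step needs attack of methanol at C6 (secured as stated; exchange at the vinylogous methoxy groups is degenerate), C- rather than O-closure (only the C–C closure is productive, the lactol being reversible) and kinetic control, secured by the absence of base and the low temperature so that 10 does not re-open by retro-aldol.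

**Step 7**
Reactants: 10 methyl (5S,6R)-2-[4-(benzyloxy)phenyl]-6-hydroxy-7,8-dimethoxy-4,9-dioxo-1-oxaspiro[4.4]nona-2,7-diene-6-carboxylate
Product: 11 methyl (5S,6R)-6-hydroxy-2-(4-hydroxyphenyl)-7,8-dimethoxy-4,9-dioxo-1-oxaspiro[4.4]nona-2,7-diene-6-carboxylate
Conditions: H2 (1 atm), 5% Pd/C, EtOAc, rt
Reagents that add atoms: none
Why: Hydrogenolysis of an aryl benzyl ether, which at 1 atm should be faster than saturation of the two push–pull (vinylogous ester) C=C bonds; the neutral, base-free medium should leave both stereocentres untouched (no retro-aldol).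

**Compound list**

1 | 2'-hydroxy-3',4',5',6'-tetramethoxyacetophenone | CC(=O)c1c(O)c(OC)c(OC)c(OC)c1OC | starting material
2 | 4-(benzyloxy)benzaldehyde | O=Cc1ccc(OCc2ccccc2)cc1 | starting material
3 | (E)-3-[4-(benzyloxy)phenyl]-1-(2-hydroxy-3,4,5,6-tetramethoxyphenyl)prop-2-en-1-one | O=C(/C=C/c1ccc(OCc2ccccc2)cc1)c1c(O)c(OC)c(OC)c(OC)c1OC | intermediate
4 | 2-[4-(benzyloxy)phenyl]-5,6,7,8-tetramethoxy-4H-chromen-4-one | O=c1cc(-c2ccc(OCc3ccccc3)cc2)oc2c(OC)c(OC)c(OC)c(OC)c12 | intermediate
5 | 2-[4-(benzyloxy)phenyl]-6,7-dimethoxy-4H-chromene-4,5,8-trione | O=C1C=C(c2ccc(OCc3ccccc3)cc2)OC2=C1C(=O)C(OC)=C(OC)C2=O | intermediate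
6 | rac-(4aR,8aR)-2-[4-(benzyloxy)phenyl]-4a,8a-epoxy-6,7-dimethoxy-4a,8a-dihydro-4H-chromene-4,5,8-trione (cis-epoxide, one enantiomer drawn) | O=C1C=C(c2ccc(OCc3ccccc3)cc2)O[C@@]4(O5)[C@]15C(=O)C(OC)=C(OC)C4=O | intermediate
7 | 2-{3-[4-(benzyloxy)phenyl]-3-oxopropanoyl}-2-hydroxy-5,6-dimethoxycyclohex-5-ene-1,3,4-trione (racemic, diketo tautomer drawn) | O=C(CC(=O)c1ccc(OCc2ccccc2)cc1)C1(O)C(=O)C(=O)C(OC)=C(OC)C1=O | intermediate
8 | 2-[4-(benzyloxy)phenyl]-8,9-dimethoxy-1-oxaspiro[4.5]deca-2,8-diene-4,6,7,10-tetrone (racemic) | O=C1C=C(c2ccc(OCc3ccccc3)cc2)OC14C(=O)C(=O)C(OC)=C(OC)C4=O | intermediate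
9 | methyl (3Z)-5-{5-[4-(benzyloxy)phenyl]-3-hydroxyfuran-2-yl}-3,4-dimethoxy-2,5-dioxopent-3-enoate (achiral) | COC(=O)C(=O)/C(OC)=C(OC)\C(=O)c1oc(-c2ccc(OCc3ccccc3)cc2)cc1O | intermediate
10 | methyl (5S,6R)-2-[4-(benzyloxy)phenyl]-6-hydroxy-7,8-dimethoxy-4,9-dioxo-1-oxaspiro[4.4]nona-2,7-diene-6-carboxylate | COC(=O)[C@@]1(O)C(OC)=C(OC)C(=O)[C@]12OC(c1ccc(OCc3ccccc3)cc1)=CC2=O | intermediate
11 | methyl (5S,6R)-6-hydroxy-2-(4-hydroxyphenyl)-7,8-dimethoxy-4,9-dioxo-1-oxaspiro[4.4]nona-2,7-diene-6-carboxylate | COC(=O)[C@@]1(O)C(OC)=C(OC)C(=O)[C@]12OC(c1ccc(O)cc1)=CC2=O | target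

**Step count and risks**

Total step count: 7. Longest linear sequence: 7 steps (1 or 2 to 11).

Steps most likely to fail:

Step 6 (proposed new method). The copper-bound closure may be outrun by an uncatalysed, hydrogen-bond-organised aldol closure of the neutral enol, with loss of enantio- and diastereocontrol. The chelating acylhydroxyfuran may also sequester the copper, or the aldol may reverse and erode the enantiomeric purity. The fallback uses known chemistry only and sets out from 8. The classical alkoxide-mediated benzilic ester rearrangement of a cyclic 1,2-dione (NaOMe, MeOH, −20 °C, then AcOH quench) is run without chiral control. It should give 10 as the racemate, that is, together with its enantiomer methyl (5R,6S)-2-[4-(benzyloxy)phenyl]-6-hydroxy-7,8-dimethoxy-4,9-dioxo-1-oxaspiro[4.4]nona-2,7-diene-6-carboxylate F1. The two are separated by preparative HPLC on a polysaccharide-based chiral stationary phase and the route is rejoined at 10. F1 should racemise through achiral 9 under the same basic conditions and can be resubmitted, as can any diastereomeric material.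

Step 4. The peroxide may add at C2 of the pyranone or displace a methoxy group at C6/C7 by addition–elimination, or base may open the pyranone before the epoxide closes. The fallback sets out from 5 and follows a Hooker-type sequence. Hydroxide (LiOH, 1.0 equiv, THF–H2O, 0 °C) opens the pyranone by addition–elimination to the salt of 2-{3-[4-(benzyloxy)phenyl]-3-oxopropanoyl}-3-hydroxy-5,6-dimethoxycyclohexa-2,5-diene-1,4-dione F2. C-hydroxylation of its triketone-type carbon with dimethyldioxirane (acetone, −20 °C) should give 7, which closes to 8 with TsOH in MeCN. The route is rejoined at 8.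

Step 5. Opening of the epoxide at the ketone-flanked C8a may be too slow, or adventitious water may cleave 8 hydrolytically at C6 and cause a premature, uncontrolled ring contraction to the free acid. The fallback sets out from 6 and excludes water. It uses the anhydrous Lewis-acid rearrangement of an α,β-epoxy ketone to a 1,3-dicarbonyl compound (BF3·OEt2, CH2Cl2, −78 °C). The epoxide opens at C8a to the O1-stabilised cation and the C4 acyl group shifts from C4a to C8a, which should lead directly to 8 without passing through 7. This fallback makes no new compound (F0) and rejoins the route at 8.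

Further compounds
F1 | step 6 | methyl (5R,6S)-2-[4-(benzyloxy)phenyl]-6-hydroxy-7,8-dimethoxy-4,9-dioxo-1-oxaspiro[4.4]nona-2,7-diene-6-carboxylate | COC(=O)[C@]1(O)C(OC)=C(OC)C(=O)[C@@]12OC(c1ccc(OCc3ccccc3)cc1)=CC2=O
F2 | step 4 | 2-{3-[4-(benzyloxy)phenyl]-3-oxopropanoyl}-3-hydroxy-5,6-dimethoxycyclohexa-2,5-diene-1,4-dione | O=C(CC(=O)c1ccc(OCc2ccccc2)cc1)C1=C(O)C(=O)C(OC)=C(OC)C1=O
F0 | step 5 | none | none
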